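- A small charge of precatalyst, 0.73 mM, has to turn over 0.79 M of starting material, so watch how fast the starting material falls, and not the end value by itself.

| flask | starting material | precatalyst | remark | time |
|---|---|---|---|---|
| midnight | 0.79 M | 0.73 mM | run made earlier |  |
| winter | 0.79 M | 1.5 mM | run made earlier |  |
| larch | 0.79 M (fed, over 5.00 h) | 0.73 mM | all but starting material at the start; starting material goes in evenly over 5.00 h, the run ends at 10 h | 10 h |
| oak | 0.79 M | 0.73 mM | a closed flask charged with all of it at once and left for 10 h | 10 h |
| alder | 0.79 M | 0.73 mM | one stirred flow tank at steady state, fed with the mixture as stated, mean residence time 10 h |  |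
| maple | 0.79 M | 0.73 mM | one stirred flow tank at steady state, fed with the mixture as stated, mean residence time 30.0 h |  |

midnight run (percent of the starting material charged)

| time / h | target / % | starting material / % |
|---|---|---|
| 0.500 | 0 | 98.9 |
| 1.50 | 5.0 | 94.7 |
| 3.00 | 15.5 | 83.5 |
| 4.00 | 27.4 | 73.3 |
| 6.00 | 46.8 | 54.2 |

winter run (percent of the starting material charged)

| time / min | target / % | starting material / % |
|---|---|---|
| 5.00 | 0 | 100.1 |
| 10.0 | 0 | 99.6 |
| 15.0 | 0.5 | 99.5 |
| 30.0 | 1.6 | 98.8 |
| 60.0 | 4.1 | 95.2 |

(standard deviation of a reading: 0.5 percentage points)

- amounts and yields of target count idle complex too
- the stated concentrations are those of everything mixed, before any reaction; amounts are the same in each set-up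
- reactions considered so far: precatalyst -> free catalyst; starting material + free catalyst <-> catalyst intermediate; free catalyst + target <-> idle complex; catalyst intermediate -> free catalyst + target
- the feed brings no volume worth counting
- the earlier runs were made in a closed, stirred flask

- the set-up with the highest amount of target at the outlet or at the end, in percent of the starting material put in ("none" if the first two lie within 2 percentage points) (larch / oak / alder / maple / none)
- amount of target at the outlet or at the end, in percent of the starting material put in, larch
- amount of target at the outlet or at the end, in percent of the starting material put in, oak
- amount of target at the outlet or at the end, in percent of the starting material put in, alder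
- amount of target at the outlet or at the end, in percent of the starting material put in, maple

- In the midnight run the starting material falls from 73.3 % to 54.2 % between 4.00 h and 6.00 h, which reads as an apparent first-order constant of 0.151 h⁻¹.
- For maple, 4.53 is the Damköhler number, the residence time counted in lifetimes of the starting material.
- Taking that constant as it stands, a tank runs at outlet strength and converts the share number/(1 + number). I reckon 81.9 % for maple and, with a number of 1.51, 60.1 % for alder.
- Oak simply continues from the last midnight reading with the same constant, so I reckon 70.4 %.
- In larch the starting material waits 7.50 h on average, so I reckon 67.8 %.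
- That ranks maple first, and you can test the constant on the midnight run. Between 0.500 h and 3.00 h the constant reads 0.0677 h⁻¹, about half of the later value.
- So one number is not enough: the constant read in the midnight run climbs, and the figures above are working values.
- The forecast names maple, with 79 % for larch, 80 % for oak, 68 % for alder and 90 % for maple: “Maple wins because its residence time is three times longer.”
- The flasks give 73.0 % for larch, 76.0 % for oak, 62.4 % for alder and 86.5 % for maple, so maple is best.

    precatalyst → free catalyst (k = 0.195 h⁻¹)
    starting material + free catalyst ⇌ catalyst intermediate (K = 4.61 M⁻¹, k = 1550 M⁻¹ h⁻¹)
    free catalyst + target ⇌ idle complex (K = 2.00 M⁻¹, k = 4.85 M⁻¹ h⁻¹)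
    catalyst intermediate → free catalyst + target (k = 437 h⁻¹)

- Maple's 86.5 % stands above the 81.9 % reckoned from 4.53, and alder's 62.4 % stands above the 60.1 % reckoned from 1.51. The half-life of precatalyst by its turning into free catalyst alone is 3.6 h, shorter than maple's mean residence time of 30.0 h. Starting material in the maple tank stands at 0.107 M.

The readings are calculated with made-up constants, noise included.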